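## Retrosynthetic overview

1. Target ⇒ 7-O-prenyl chroman-4-one (C3=C4 from the C4 ketone by reduction and dehydration) ⇒ 7-hydroxy-5-[2-(4-hydroxyphenyl)ethyl]-2,2-dimethylchroman-4-one (O–prenyl bond).
2. That chromanone ⇒ cross-conjugated ynone + 1-methoxy-1,3-bis(silyloxy)butadiene: Diels–Alder (bonds C4a–C8a and C5–C6), loss of MeOH, then oxa-Michael (bond O1–C2), all in one pot.
3. Ynone ⇒ 4-aryl-but-1-yne + senecioyl chloride; alkyne ⇒ raspberry ketone; diene ⇒ methyl acetoacetate.
4. Ring order: the 4-hydroxyphenyl ring is bought; the central benzene ring and then the pyran ring are made in the same operation; nothing else is cyclised.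

Assumption: the target has no stereocentre, so no enantioselective step is needed; the stereocentres of 14 and 19 are racemic and are erased in the step that creates them.

Convention: enolates and organometallics generated on purpose before an electrophile is added (3, 5, 8, 9) are numbered; phenoxide or alkoxide salts of a listed compound are written as that compound.

## Route

Step 1
Reactants: 1 4-(4-hydroxyphenyl)butan-2-one (raspberry ketone)
Product: 2 4-{4-[(tert-butyldimethylsilyl)oxy]phenyl}butan-2-one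
Conditions: TBSCl (1.2 equiv), imidazole (2 equiv), DMF, rt
Reagents that add atoms: tert-butyldimethylsilyl chloride (TBSCl), CC(C)(C)[Si](C)(C)Cl
Why: Imidazole-mediated O-silylation (Corey TBS protection) of the only acidic OH, needed because the next two steps use LDA and a Grignard reagent, and the silyl ether comes off again at no cost in step 5; no stereocentre.

Step 2
Reactants: 2 4-{4-[(tert-butyldimethylsilyl)oxy]phenyl}butan-2-one
Product: 6 tert-butyl[4-(but-3-yn-1-yl)phenoxy]dimethylsilane, via lithium enolate 3 (not isolated), via enol phosphate 4 (not isolated), via lithium acetylide 5 (not isolated)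
Conditions: LDA (1.1 equiv), THF, −78 °C; ClP(O)(OEt)2 (1.15 equiv), −78 °C → rt; then LDA (2.3 equiv), THF, −78 °C → rt; H2O
Reagents that add atoms: LDA, [Li]N(C(C)C)C(C)C, gives the Li of 3 and 5; diethyl chlorophosphate, CCOP(=O)(Cl)OCC, gives the phosphate of 4; no reagent atom other than H stays in 6
Why: Negishi methyl-ketone-to-alkyne conversion: LDA at −78 °C gives the kinetic CH3-side enolate 3, O-phosphorylation gives the terminal enol phosphate 4, and LDA-induced β-elimination of diethyl phosphate gives the acetylide 5, protonated on quench; no stereocentre.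

Step 3
Reactants: 6 tert-butyl[4-(but-3-yn-1-yl)phenoxy]dimethylsilane; 7 3-methylbut-2-enoyl chloride (senecioyl chloride)
Product: 10 8-{4-[(tert-butyldimethylsilyl)oxy]phenyl}-2-methyloct-2-en-5-yn-4-one, via alkynylmagnesium bromide 8 (not isolated), via alkynylzinc chloride 9 (not isolated)
Conditions: EtMgBr (1.05 equiv), THF, 0 → 40 °C; ZnCl2 (1.1 equiv), 0 °C → rt; 7 (1.2 equiv), Pd(PPh3)4 (3 mol %), 0 °C → rt
Reagents that add atoms: ethylmagnesium bromide, CC[Mg]Br, gives the MgBr of 8; zinc chloride, Cl[Zn]Cl, gives the ZnCl of 9; no reagent atom other than H stays in 10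
Why: Magnesiation of the terminal alkyne with EtMgBr (ethane evolves), transmetalation to the alkynylzinc chloride and Negishi acylation (Pd(0)-catalysed coupling with an acid chloride), which stops at the ketone and, being amine-free, cannot turn the senecioyl chloride into a vinylketene; no stereocentre.

Step 4
Reactants: 11 methyl acetoacetate
Product: 13 1-methoxy-1,3-bis[(trimethylsilyl)oxy]buta-1,3-diene (Chan's diene), via silyl enol ether 12 (not isolated)
Conditions: TMSOTf (2.2 equiv), Et3N (2.5 equiv), Et2O, 0 °C → rt; decant from the triflate salt, distil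
Reagents that add atoms: trimethylsilyl trifluoromethanesulfonate (TMSOTf), C[Si](C)(C)OS(=O)(=O)C(F)(F)F
Why: Double O-silylation of a β-keto ester with TMSOTf/Et3N (Simchen conditions): the enol ether 12 forms first and its γ-CH3 is then deprotonated and silylated on oxygen to the ketene acetal; the double-bond geometry is irrelevant for step 5.

Step 5
Reactants: 10 8-{4-[(tert-butyldimethylsilyl)oxy]phenyl}-2-methyloct-2-en-5-yn-4-one; 13 1-methoxy-1,3-bis[(trimethylsilyl)oxy]buta-1,3-diene
Product: 16 7-hydroxy-5-[2-(4-hydroxyphenyl)ethyl]-2,2-dimethyl-2,3-dihydro-4H-chromen-4-one, via cycloadduct 14 (not isolated), via dihydroxyaryl enone 15 (not isolated)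
Conditions: 13 (2.5 equiv), toluene (2 M), 90 °C, 24 h; then TBAF (4 equiv), THF, 0 → 40 °C; AcOH
Reagents that add atoms: none
Why: Normal-demand Diels–Alder reaction of a Chan/Brassard-type diene with the ynone triple bond (nucleophilic CH2 terminus to the β-carbon, ketene-acetal carbon to the acyl-bearing α-carbon, as in the orsellinate synthesis from a butynoate), then fluoride-triggered eliminative aromatisation (loss of MeOH) with global desilylation, then 6-endo oxa-Michael addition of the ortho-phenoxide of 15 to the β,β-dimethyl enone, so the benzene and pyranone rings are both made in this pot with the 5-alkyl/7-oxygen pattern fixed by the cycloaddition; the stereocentre of 14 is racemic and is destroyed on aromatisation.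

Step 6
Reactants: 16 7-hydroxy-5-[2-(4-hydroxyphenyl)ethyl]-2,2-dimethyl-2,3-dihydro-4H-chromen-4-one; 17 1-bromo-3-methylbut-2-ene (prenyl bromide)
Product: 18 5-[2-(4-hydroxyphenyl)ethyl]-2,2-dimethyl-7-[(3-methylbut-2-en-1-yl)oxy]-2,3-dihydro-4H-chromen-4-one
Conditions: 17 (1.05 equiv), K2CO3 (1.05 equiv), acetone, rt → 45 °C
Reagents that add atoms: none
Why: Williamson etherification made chemoselective by acidity: the 7-OH is para to the ring ketone (vinylogous acid, pKa about 8) while the 4'-OH is an ordinary alkylphenol (pKa about 10), so one equivalent of carbonate generates and alkylates only the 7-phenoxide; no stereocentre.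

Step 7
Reactants: 18 5-[2-(4-hydroxyphenyl)ethyl]-2,2-dimethyl-7-[(3-methylbut-2-en-1-yl)oxy]-2,3-dihydro-4H-chromen-4-one
Product: 20 4-(2-{2,2-dimethyl-7-[(3-methylbut-2-en-1-yl)oxy]-2H-chromen-5-yl}ethyl)phenol (target), via chromanol 19 (not isolated)
Conditions: NaBH4 (2 equiv), MeOH–THF, 0 °C → rt; H2O, extract into toluene; p-TsOH·H2O (5 mol %), toluene, 50 °C
Reagents that add atoms: none
Why: Borohydride reduction to the benzylic alcohol 19, then acid-catalysed E1 dehydration through the para-alkoxy-stabilised benzylic cation (the precocene-type chromanone-to-chromene sequence), which gives the conjugated C3=C4 double bond; the stereocentre of 19 is racemic and is removed again.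

## Compound list

1 | 4-(4-hydroxyphenyl)butan-2-one | CC(=O)CCc1ccc(O)cc1 | starting material
2 | 4-{4-[(tert-butyldimethylsilyl)oxy]phenyl}butan-2-one | CC(=O)CCc1ccc(O[Si](C)(C)C(C)(C)C)cc1 | intermediate
3 | lithium 4-{4-[(tert-butyldimethylsilyl)oxy]phenyl}but-1-en-2-olate (kinetic enolate of 2) | [Li]OC(=C)CCc1ccc(O[Si](C)(C)C(C)(C)C)cc1 | intermediate
4 | 4-{4-[(tert-butyldimethylsilyl)oxy]phenyl}but-1-en-2-yl diethyl phosphate | CCOP(=O)(OCC)OC(=C)CCc1ccc(O[Si](C)(C)C(C)(C)C)cc1 | intermediate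
5 | (4-{4-[(tert-butyldimethylsilyl)oxy]phenyl}but-1-yn-1-yl)lithium | [Li]C#CCCc1ccc(O[Si](C)(C)C(C)(C)C)cc1 | intermediate
6 | tert-butyl[4-(but-3-yn-1-yl)phenoxy]dimethylsilane | C#CCCc1ccc(O[Si](C)(C)C(C)(C)C)cc1 | intermediate
7 | 3-methylbut-2-enoyl chloride | CC(C)=CC(=O)Cl | starting material
8 | (4-{4-[(tert-butyldimethylsilyl)oxy]phenyl}but-1-yn-1-yl)magnesium bromide | Br[Mg]C#CCCc1ccc(O[Si](C)(C)C(C)(C)C)cc1 | intermediate
9 | (4-{4-[(tert-butyldimethylsilyl)oxy]phenyl}but-1-yn-1-yl)zinc chloride | Cl[Zn]C#CCCc1ccc(O[Si](C)(C)C(C)(C)C)cc1 | intermediate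
10 | 8-{4-[(tert-butyldimethylsilyl)oxy]phenyl}-2-methyloct-2-en-5-yn-4-one | CC(C)=CC(=O)C#CCCc1ccc(O[Si](C)(C)C(C)(C)C)cc1 | intermediate
11 | methyl acetoacetate (methyl 3-oxobutanoate) | COC(=O)CC(C)=O | starting material
12 | methyl 3-[(trimethylsilyl)oxy]but-2-enoate (E/Z mixture) | COC(=O)C=C(C)O[Si](C)(C)C | intermediate
13 | 1-methoxy-1,3-bis[(trimethylsilyl)oxy]buta-1,3-diene (ketene-acetal geometry not defined) | COC(O[Si](C)(C)C)=CC(=C)O[Si](C)(C)C | intermediate
14 | 1-[2-(2-{4-[(tert-butyldimethylsilyl)oxy]phenyl}ethyl)-6-methoxy-4,6-bis[(trimethylsilyl)oxy]cyclohexa-1,4-dien-1-yl]-3-methylbut-2-en-1-one (racemic) | COC1(O[Si](C)(C)C)C=C(O[Si](C)(C)C)CC(CCc2ccc(O[Si](C)(C)C(C)(C)C)cc2)=C1C(=O)C=C(C)C | intermediate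
15 | 1-{2,4-dihydroxy-6-[2-(4-hydroxyphenyl)ethyl]phenyl}-3-methylbut-2-en-1-one | CC(C)=CC(=O)c1c(O)cc(O)cc1CCc1ccc(O)cc1 | intermediate
16 | 7-hydroxy-5-[2-(4-hydroxyphenyl)ethyl]-2,2-dimethyl-2,3-dihydro-4H-chromen-4-one | CC1(C)CC(=O)c2c(CCc3ccc(O)cc3)cc(O)cc2O1 | intermediate
17 | 1-bromo-3-methylbut-2-ene (prenyl bromide) | CC(C)=CCBr | starting material
18 | 5-[2-(4-hydroxyphenyl)ethyl]-2,2-dimethyl-7-[(3-methylbut-2-en-1-yl)oxy]-2,3-dihydro-4H-chromen-4-one | CC1(C)CC(=O)c2c(CCc3ccc(O)cc3)cc(OCC=C(C)C)cc2O1 | intermediate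
19 | 5-[2-(4-hydroxyphenyl)ethyl]-2,2-dimethyl-7-[(3-methylbut-2-en-1-yl)oxy]-3,4-dihydro-2H-chromen-4-ol (racemic) | CC1(C)CC(O)c2c(CCc3ccc(O)cc3)cc(OCC=C(C)C)cc2O1 | intermediate
20 | 4-(2-{2,2-dimethyl-7-[(3-methylbut-2-en-1-yl)oxy]-2H-chromen-5-yl}ethyl)phenol | CC(C)=CCOc1cc(CCc2ccc(O)cc2)c2c(c1)OC(C)(C)C=C2 | target

## Step count and risks

Total steps: 7. Longest linear sequence: 6 (steps 1 → 2 → 3 → 5 → 6 → 7; step 4 is the side branch).

Steps most likely to fail:

**Step 5.** The acyclic bis-silyl diene is heat-sensitive and the ynone carries a β-alkyl group, so the cycloaddition may stall, or give a Michael adduct that does not close. The fallback sets out from 10 and comes back at 16, replacing eliminative aromatisation by an Alder–Rickert sequence. Dimedone is bis-silylated (TMSOTf, Et3N) to the thermally robust 5,5-dimethyl-1,3-bis[(trimethylsilyl)oxy]cyclohexa-1,3-diene F1. Heated neat with 10 at 140 °C, it gives with the same regiochemistry the bicyclo[2.2.2]octadiene adduct F2. This loses 2-methylpropene by retro-Diels–Alder to the bis-TMS resorcinyl senecioyl ketone F3. TBAF in THF then desilylates F3 to 15, which closes to 16.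

**Step 6.** Selectivity rests only on the acidity difference; the bis-ether or the 4'-O-ether may form. The fallback sets out from the crude cycloadduct 14 and comes back at 18, keeping the silyl ether as a protecting group. Compound 14 is unmasked with 1 M HCl in THF at 0 °C, which removes the TMS groups and methanol and aromatises but leaves the aryl TBS ether, giving 1-[2-(2-{4-[(tert-butyldimethylsilyl)oxy]phenyl}ethyl)-4,6-dihydroxyphenyl]-3-methylbut-2-en-1-one F4. NaOAc in EtOH at 60 °C then closes the ring to 5-(2-{4-[(tert-butyldimethylsilyl)oxy]phenyl}ethyl)-7-hydroxy-2,2-dimethylchroman-4-one F5. Its single free OH is alkylated with 17 (K2CO3, acetone) to the 7-prenyl ether of the TBS-protected chromanone F6. TBAF in THF at 0 °C cleaves the silyl ether to give 18.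

**Step 7.** Acid meets an aryl prenyl ether and an electron-rich chromene, so ether cleavage or chromene dimerisation is possible; the hindered, electron-rich ketone may also reduce slowly. The fallback sets out from 18 and comes back at 20, using a base-mediated Shapiro reaction instead of reduction and acid. Compound 18 is condensed with TsNHNH2 (EtOH, cat. AcOH, 70 °C) to the chromanone tosylhydrazone F7. LDA (3.3 equiv, one for the phenol) in THF, −78 °C → rt, deprotonates C3; loss of sulfinate and N2 gives the C4-lithiated chromene lithium phenoxide F8, which is protonated on water quench to 20.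

## Further compounds

F1 | step 5 | 5,5-dimethyl-1,3-bis[(trimethylsilyl)oxy]cyclohexa-1,3-diene | CC1(C)CC(O[Si](C)(C)C)=CC(O[Si](C)(C)C)=C1
F2 | step 5 | 1-[5-(2-{4-[(tert-butyldimethylsilyl)oxy]phenyl}ethyl)-8,8-dimethyl-1,3-bis[(trimethylsilyl)oxy]bicyclo[2.2.2]octa-2,5-dien-6-yl]-3-methylbut-2-en-1-one (racemic) | C[Si](C)(C)OC12CC(C)(C)C(C(O[Si](C)(C)C)=C1)C(CCc1ccc(O[Si](C)(C)C(C)(C)C)cc1)=C2C(=O)C=C(C)C
F3 | step 5 | 1-[2-(2-{4-[(tert-butyldimethylsilyl)oxy]phenyl}ethyl)-4,6-bis[(trimethylsilyl)oxy]phenyl]-3-methylbut-2-en-1-one | CC(C)=CC(=O)c1c(O[Si](C)(C)C)cc(O[Si](C)(C)C)cc1CCc1ccc(O[Si](C)(C)C(C)(C)C)cc1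
F4 | step 6 | 1-[2-(2-{4-[(tert-butyldimethylsilyl)oxy]phenyl}ethyl)-4,6-dihydroxyphenyl]-3-methylbut-2-en-1-one | CC(C)=CC(=O)c1c(O)cc(O)cc1CCc1ccc(O[Si](C)(C)C(C)(C)C)cc1
F5 | step 6 | 5-(2-{4-[(tert-butyldimethylsilyl)oxy]phenyl}ethyl)-7-hydroxy-2,2-dimethyl-2,3-dihydro-4H-chromen-4-one | CC1(C)CC(=O)c2c(CCc3ccc(O[Si](C)(C)C(C)(C)C)cc3)cc(O)cc2O1
F6 | step 6 | 5-(2-{4-[(tert-butyldimethylsilyl)oxy]phenyl}ethyl)-2,2-dimethyl-7-[(3-methylbut-2-en-1-yl)oxy]-2,3-dihydro-4H-chromen-4-one | CC1(C)CC(=O)c2c(CCc3ccc(O[Si](C)(C)C(C)(C)C)cc3)cc(OCC=C(C)C)cc2O1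
F7 | step 7 | N'-{5-[2-(4-hydroxyphenyl)ethyl]-2,2-dimethyl-7-[(3-methylbut-2-en-1-yl)oxy]-2,3-dihydro-4H-chromen-4-ylidene}-4-methylbenzenesulfonohydrazide | CC1(C)CC(=NNS(=O)(=O)c2ccc(C)cc2)c2c(CCc3ccc(O)cc3)cc(OCC=C(C)C)cc2O1
F8 | step 7 | lithium 4-(2-{4-lithio-2,2-dimethyl-7-[(3-methylbut-2-en-1-yl)oxy]-2H-chromen-5-yl}ethyl)phenolate | [Li]Oc1ccc(CCc2cc(OCC=C(C)C)cc3OC(C)(C)C=C([Li])c23)cc1
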